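The data were computed with constants of no real substance; the scatter is artificial.

We start with the loss.

| flask | starting material | remark | time |
|---|---|---|---|
| ochre | 26 mM | the very flask that is asked about, followed so far |  |
| grey | 39 mM | run made earlier |  |
| flask | 26 mM |  | 2.5 d |

| run | time / h | intermediate / % | target / % | starting material / % |
|---|---|---|---|---|
| ochre | 5.00 | 14.0 | 0.2 | 83.7 |
| ochre | 6.00 | 15.6 | 0 | 80.6 |
| ochre | 8.00 | 18.7 | 0 | 74.6 |
| ochre | 12.0 | 23.4 | 0.3 | 64.8 |
| ochre | 15.0 | 24.6 | 0 | 58.4 |
| ochre | 20.0 | 25.2 | 0.8 | 48.3 |
| ochre | 30.0 | 22.2 | 1.0 | 33.9 |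
| grey | 5.00 | 13.6 | 0.4 | 83.4 |
| grey | 6.00 | 15.3 | 0 | 80.6 |
| grey | 8.00 | 18.9 | 0.1 | 74.3 |
| grey | 10.0 | 20.9 | 0 | 69.6 |
| grey | 15.0 | 24.4 | 0 | 58.1 |
| grey | 20.0 | 25.4 | 0.4 | 48.1 |
| grey | 25.0 | 23.8 | 0.5 | 40.2 |

(standard deviation of a reading: 0.3 percentage points)

- the analysis behind the earlier runs scatters by 0.3 percentage points, standard deviation
- a reading or a percentage of target counts all its forms, free or not
- a reading of starting material is of its free form alone

1. time up to 2.5 d at which intermediate stands highest
2. the amount of intermediate, in percent of the starting material charged, at that time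

In the ochre flask, starting material falls with one constant, kA = 0.0362 h⁻¹. The grey run at 39 mM reads 25.4 % of intermediate at 20.0 h, against 25.2 % in the ochre run at 26 mM, so we reckon both steps as first order.

At the very start of the ochre run, c(intermediate) is near zero and climbs at the pace set by kA. Target reads just 1.0 % even at 30.0 h. Yet between 15.0 h and 30.0 h the sum of the three readings drops by 26 percentage points, while intermediate averages 24.0 %. We take this as a drain on intermediate, with kI = 0.0719 h⁻¹.

The quantity we carry is the drain ratio, kI over kA, 1.99: how many times faster intermediate is lost than starting material, each reckoned per unit of itself. At the top of intermediate, making meets draining, and c(intermediate)/c(starting material) equals its inverse. By our reckoning that comes at ln(ratio)/(kI − kA) = 0.801 d, earlier than the limit of 2.5 d, with a height of 25.1 %. After that, draining outruns making and both fall.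

The forecast gives 0.79 d and 25.3 %, holding that “intermediate is draining first order into something unseen”.

The flask gives 0.796 d and 24.9 %.

    starting material → intermediate (k = 6.00 × 10⁻⁴ min⁻¹)
    intermediate → target (k = 2.58 × 10⁻⁵ min⁻¹)
    starting material + target ⇌ idle adduct, settled at all times (K = 373 L mol⁻¹)
    intermediate → decomposed reagent (k = 0.00118 min⁻¹)

At that time in the asked flask, intermediate over starting material stands at 0.498, and the inverse drain ratio is 0.503. A neighbouring flask with the same charge, stopped at 15 h, earlier than the top, reached 24.2 %, where the ratio reckons 24.3 %. At 0.670 d in the asked flask, intermediate turns into decomposed reagent 46 times as fast as into target, a selectivity factor already 46 just after the start. At 2.50 d the asked flask holds 76.2 % of decomposed reagent against 1.67 % of target.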